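**Strategy.** Ring A is closed last, by a nickel-catalysed reductive alkyne–aldehyde cyclization that joins the aldehyde carbon C3 to the internal alkyne carbon C4 (eudesmane numbering; ring A = C1–C5/C10, ring B = C5–C10, C14 = angular methyl, C15 = exocyclic methylene). In one operation this creates the 2-methylidenecyclohexanol unit of ring A: the C3–C4 bond, the exocyclic C4=C15 methylene and the equatorial C3 carbinol, which is the feature of the target that the step exploits. The precursor is a monocyclic ring-B ynal with an ethynyl group on C5 and a 3-oxopropyl chain on quaternary C10, trans-diequatorial; ring B comes from a catalytic enantioselective Diels–Alder reaction.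

Key step: step 9

Assumption: the sense of induction of the two reagent-controlled steps is taken from the accepted models (step 2: the (S)-prolinol-derived oxazaborolidinium exposes the Re face of the formyl-bearing carbon of a 2-methyl enal; step 6: the allylborane of the (−)-α-pinene series gives the (R)-carbinol when the aldehyde substituent outranks allyl); if either proves opposite, the mirror-image catalyst or reagent is used.

**Route**

Step 1
Reactants: 1 3-methylbut-1-yne; 2 ethylene
Product: 3 2-(propan-2-yl)buta-1,3-diene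
Conditions: second-generation Grubbs catalyst RuCl2(=CHPh)(PCy3)(H2IMes) (3 mol%), ethylene (3 atm), toluene, 60 °C, sealed vessel; distillation
Reagents that add atoms: none
Why: Ruthenium-carbene enyne cross-metathesis of a terminal alkyne with ethylene transfers the two methylene units of ethylene to the alkyne carbons and gives the 2-substituted 1,3-diene without by-product; no stereocentre is formed.

Step 2
Reactants: 3 2-(propan-2-yl)buta-1,3-diene; 4 ethyl (2E)-3-methyl-4-oxobut-2-enoate
Product: 5 ethyl (1R,6R)-6-formyl-6-methyl-3-(propan-2-yl)cyclohex-3-ene-1-carboxylate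
Conditions: (S)-3,3-diphenyl-1-(o-tolyl)tetrahydro-1H,3H-pyrrolo[1,2-c][1,3,2]oxazaborole·Tf2NH (20 mol%), 3 (2 equiv), CH2Cl2, −78 → −20 °C
Reagents that add atoms: none
Why: Catalytic enantioselective Diels–Alder reaction: the chiral oxazaborolidinium binds the formyl group (the more Lewis-basic carbonyl) of the 2-methyl enal so that the 2-alkyl diene adds with para orientation (C7 opposite C10), suprafacial addition carries the E geometry into the trans relation of CHO on C10 and CO2Et on C5, and the shielded enal face fixes both new stereocentres (C10 R, C5 R) at once.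

Step 3
Reactants: 5 ethyl (1R,6R)-6-formyl-6-methyl-3-(propan-2-yl)cyclohex-3-ene-1-carboxylate
Product: 7 (3aR,5S,6R,7aR)-5-hydroxy-3a-methyl-6-(propan-2-yl)hexahydro-2-benzofuran-1(3H)-one, via diol ester 6 (not isolated)
Conditions: BH3·THF (2.5 equiv), THF, 0 °C → rt; NaBO3·4H2O, H2O, rt; then p-TsOH (cat.), toluene, 50 °C
Reagents that add atoms: sodium perborate, O[B-]1(O)OO[B-](O)(O)OO1.[Na+].[Na+]
Why: Hydroboration–oxidation: borane first reduces the aldehyde and then adds syn and anti-Markovnikov to the C7=C8 alkene from the α face, which is opposite the pseudoaxial C14 methyl and is also the face of the C1–O–B tether, so that oxidation with retention gives the 8α-hydroxyl and 7α-H (isopropyl equatorial), and acid-catalysed lactonization of the C1 alcohol onto the C4 ester then differentiates the two carbonyl carbons.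

Step 4
Reactants: 7 (3aR,5S,6R,7aR)-5-hydroxy-3a-methyl-6-(propan-2-yl)hexahydro-2-benzofuran-1(3H)-one
Product: 9 (1S,2R,4S,5R)-4-ethynyl-5-(hydroxymethyl)-5-methyl-2-(propan-2-yl)cyclohexan-1-ol, via lactol 8 (not isolated)
Conditions: i-Bu2AlH (2.3 equiv), CH2Cl2, −78 °C; then MeOH, K2CO3, dimethyl (1-diazo-2-oxopropyl)phosphonate, 0 °C → rt
Reagents that add atoms: dimethyl (1-diazo-2-oxopropyl)phosphonate, CC(=O)C(=[N+]=[N-])P(=O)(OC)OC
Why: Partial reduction of the lactone to the lactol followed by Seyferth–Gilbert homologation with the Ohira–Bestmann reagent turns the C4 carbonyl into the terminal alkyne C4≡C15 and uncovers the C1 alcohol in one pot; C5 is not touched because the open hydroxy aldehyde is trapped faster than this hindered α-branched aldehyde can enolize.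

Step 5
Reactants: 9 (1S,2R,4S,5R)-4-ethynyl-5-(hydroxymethyl)-5-methyl-2-(propan-2-yl)cyclohexan-1-ol
Product: 10 (1R,2S,4R,5S)-2-ethynyl-5-hydroxy-1-methyl-4-(propan-2-yl)cyclohexane-1-carbaldehyde
Conditions: TEMPO (10 mol%), PhI(OAc)2 (1.2 equiv), CH2Cl2, rt
Reagents that add atoms: none
Why: Oxoammonium (TEMPO) oxidation with PhI(OAc)2 as terminal oxidant is selective for the primary alcohol over the secondary C8 hydroxyl on steric grounds and stops at the non-enolizable C1 aldehyde.

Step 6
Reactants: 10 (1R,2S,4R,5S)-2-ethynyl-5-hydroxy-1-methyl-4-(propan-2-yl)cyclohexane-1-carbaldehyde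
Product: 11 (1S,2R,4S,5R)-4-ethynyl-5-[(1R)-1-hydroxybut-3-en-1-yl]-5-methyl-2-(propan-2-yl)cyclohexan-1-ol
Conditions: B-allylbis(isopinocampheyl)borane of the (−)-α-pinene series (lIpc2B-allyl, 2.5 equiv), Et2O, −78 °C; then NaOH, H2O2, 0 °C → rt
Reagents that add atoms: B-allylbis(isopinocampheyl)borane, C=CCB([C@H]1C[C@H]2C[C@@H]([C@@H]1C)C2(C)C)[C@H]1C[C@H]2C[C@@H]([C@@H]1C)C2(C)C
Why: Brown allylation through a closed six-membered chair transition state is reagent-controlled, the isopinocampheyl groups of the (−)-α-pinene series directing allyl to the aldehyde face that gives the (R)-carbinol at C1, and the excess of reagent absorbs the free C8 hydroxyl.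

Step 7
Reactants: 11 (1S,2R,4S,5R)-4-ethynyl-5-[(1R)-1-hydroxybut-3-en-1-yl]-5-methyl-2-(propan-2-yl)cyclohexan-1-ol
Product: 12 tert-butyl({(1R)-1-[(1R,2S,4R,5S)-5-{[tert-butyl(dimethyl)silyl]oxy}-2-ethynyl-1-methyl-4-(propan-2-yl)cyclohexyl]but-3-en-1-yl}oxy)dimethylsilane
Conditions: TBSOTf (3 equiv), 2,6-lutidine (5 equiv), CH2Cl2, 0 °C → rt
Reagents that add atoms: tert-butyldimethylsilyl triflate, CC(C)(C)[Si](C)(C)OS(=O)(=O)C(F)(F)F
Why: Silyl triflate with 2,6-lutidine silylates both the hindered neopentyl C1 alcohol and the C8 alcohol as robust TBS ethers that survive the following oxidative and reductive steps.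

Step 8
Reactants: 12 bis-TBS ether (name as in step 7)
Product: 13 (3R)-3-{[tert-butyl(dimethyl)silyl]oxy}-3-[(1R,2S,4R,5S)-5-{[tert-butyl(dimethyl)silyl]oxy}-2-ethynyl-1-methyl-4-(propan-2-yl)cyclohexyl]propanal
Conditions: OsO4 (2 mol%), NaIO4 (4 equiv), 2,6-lutidine, 1,4-dioxane/H2O, rt
Reagents that add atoms: osmium tetroxide (catalytic oxygen carrier), O=[Os](=O)(=O)=O; sodium periodate (terminal oxygen source), [Na+].[O-]I(=O)(=O)=O
Why: Lemieux–Johnson oxidation (catalytic dihydroxylation with periodate cleavage) cuts the monosubstituted alkene to the C3 aldehyde, while the terminal alkyne, much less reactive towards OsO4, and the silyl ethers remain intact.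

Step 9
Reactants: 13 ynal (name as in step 8)
Product: 15 (2S,4R,4aR,6S,7R,8aS)-4,6-bis{[tert-butyl(dimethyl)silyl]oxy}-4a-methyl-1-methylidene-7-(propan-2-yl)decahydronaphthalen-2-ol, via triethylsilyl ether 14 (not isolated)
Conditions: Ni(cod)2 (20 mol%), PBu3 (40 mol%), Et3SiH (5 equiv), THF, rt, slow addition of 13 (0.01 M); then PPTS, MeOH, 0 °C
Reagents that add atoms: none
Why: Zerovalent nickel binds the alkyne and the aldehyde and undergoes oxidative cyclization to a five-membered oxanickelacycle (Ni–O–C3–C4=C15), which forms the C3–C4 bond; σ-bond metathesis with Et3SiH and C–H reductive elimination then deliver the exocyclic C4=C15H2 and the C3–OSiEt3 group, and mild methanolysis frees only this allylic silyl ether. The closest known reaction type is the nickel-catalysed reductive cyclization of ynals with trialkylsilanes. Ring A closes in a 6-exo-dig mode, the tether C5–C10–C1–C2 being held trans-diequatorial on ring B so that only the trans-fused decalin can form. The new stereocentre C3 is controlled by the metallacycle: O, C3, C4 and C15 must be nearly coplanar, which is possible only when the C3–O bond lies in the plane of the exocyclic alkene, that is equatorial (3β) on the chair of ring A. The step needs cyclization to outrun oligomerization and hydrosilylation of the terminal alkyne and hydrosilylation of the aldehyde; the quaternary C10 (gem-disubstituent effect), the preorganized diequatorial tether and slow addition at high dilution secure this, and the tether length enforces the exo regiochemistry.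

Step 10
Reactants: 16 caffeic acid
Product: 18 (2E)-3-{3,4-bis[(tert-butyldimethylsilyl)oxy]phenyl}prop-2-enoic acid, via silyl ester 17 (not isolated)
Conditions: TBSCl (3.5 equiv), imidazole (7 equiv), DMF, rt; then AcOH, THF, H2O, rt
Reagents that add atoms: tert-butyldimethylsilyl chloride, CC(C)(C)[Si](C)(C)Cl
Why: Exhaustive silylation followed by selective hydrolysis of the labile silyl ester, which aqueous acetic acid cleaves much faster than aryl silyl ethers, gives the catechol-protected acid with the E alkene untouched.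

Step 11
Reactants: 15 allylic alcohol (name as in step 9); 18 (2E)-3-{3,4-bis[(tert-butyldimethylsilyl)oxy]phenyl}prop-2-enoic acid
Product: 19 (2S,4R,4aR,6S,7R,8aS)-4,6-bis{[tert-butyl(dimethyl)silyl]oxy}-4a-methyl-1-methylidene-7-(propan-2-yl)decahydronaphthalen-2-yl (2E)-3-{3,4-bis[(tert-butyldimethylsilyl)oxy]phenyl}prop-2-enoate
Conditions: DCC (1.5 equiv), DMAP (0.5 equiv), CH2Cl2, 0 °C → rt
Reagents that add atoms: none
Why: Steglich esterification (carbodiimide activation with DMAP as acyl-transfer catalyst) acylates the only free hydroxyl, the equatorial allylic C3 alcohol, with retention at C3.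

Step 12
Reactants: 19 tetrasilylated ester (name as in step 11)
Product: 20 (2S,4R,4aR,6S,7R,8aS)-4,6-dihydroxy-4a-methyl-1-methylidene-7-(propan-2-yl)decahydronaphthalen-2-yl (2E)-3-(3,4-dihydroxyphenyl)prop-2-enoate (CNP0264533.1)
Conditions: HF·pyridine, pyridine, THF, 0 °C → rt
Reagents that add atoms: none
Why: Fluoride-mediated desilylation under buffered acidic conditions removes the two aryl and two alkyl TBS groups without hydrolysing or migrating the allylic cinnamate, isomerizing the exocyclic alkene or oxidizing the catechol.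

**Compound list**

1 | 3-methylbut-1-yne | C#CC(C)C | starting material
2 | ethylene | C=C | starting material
3 | 2-(propan-2-yl)buta-1,3-diene | C=CC(=C)C(C)C | intermediate
4 | ethyl (2E)-3-methyl-4-oxobut-2-enoate | CCOC(=O)/C=C(\C)C=O | starting material
5 | ethyl (1R,6R)-6-formyl-6-methyl-3-(propan-2-yl)cyclohex-3-ene-1-carboxylate | O=C[C@]1(C)CC=C(C(C)C)C[C@H]1C(=O)OCC | intermediate
6 | ethyl (1R,2R,4S,5R)-4-hydroxy-2-(hydroxymethyl)-2-methyl-5-(propan-2-yl)cyclohexane-1-carboxylate | OC[C@]1(C)C[C@H](O)[C@@H](C(C)C)C[C@H]1C(=O)OCC | intermediate (not isolated)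
7 | (3aR,5S,6R,7aR)-5-hydroxy-3a-methyl-6-(propan-2-yl)hexahydro-2-benzofuran-1(3H)-one (trans-fused lactone) | O=C1OC[C@]2(C)C[C@H](O)[C@@H](C(C)C)C[C@@H]12 | intermediate
8 | (3aR,5S,6R,7aR)-3a-methyl-6-(propan-2-yl)octahydro-2-benzofuran-1,5-diol (lactol, anomer mixture) | OC1OC[C@]2(C)C[C@H](O)[C@@H](C(C)C)C[C@@H]12 | intermediate (not isolated)
9 | (1S,2R,4S,5R)-4-ethynyl-5-(hydroxymethyl)-5-methyl-2-(propan-2-yl)cyclohexan-1-ol | OC[C@]1(C)C[C@H](O)[C@@H](C(C)C)C[C@H]1C#C | intermediate
10 | (1R,2S,4R,5S)-2-ethynyl-5-hydroxy-1-methyl-4-(propan-2-yl)cyclohexane-1-carbaldehyde | O=C[C@]1(C)C[C@H](O)[C@@H](C(C)C)C[C@H]1C#C | intermediate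
11 | (1S,2R,4S,5R)-4-ethynyl-5-[(1R)-1-hydroxybut-3-en-1-yl]-5-methyl-2-(propan-2-yl)cyclohexan-1-ol | C=CC[C@@H](O)[C@]1(C)C[C@H](O)[C@@H](C(C)C)C[C@H]1C#C | intermediate
12 | bis-TBS ether of 11 | C=CC[C@@H](O[Si](C)(C)C(C)(C)C)[C@]1(C)C[C@H](O[Si](C)(C)C(C)(C)C)[C@@H](C(C)C)C[C@H]1C#C | intermediate
13 | (3R)-3-(TBS-oxy)-3-[(1R,2S,4R,5S)-5-(TBS-oxy)-2-ethynyl-1-methyl-4-(propan-2-yl)cyclohexyl]propanal | O=CC[C@@H](O[Si](C)(C)C(C)(C)C)[C@]1(C)C[C@H](O[Si](C)(C)C(C)(C)C)[C@@H](C(C)C)C[C@H]1C#C | intermediate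
14 | triethylsilyl ether of 15 | C=C1[C@@H](O[Si](CC)(CC)CC)C[C@@H](O[Si](C)(C)C(C)(C)C)[C@]2(C)C[C@H](O[Si](C)(C)C(C)(C)C)[C@@H](C(C)C)C[C@@H]12 | intermediate (not isolated)
15 | (2S,4R,4aR,6S,7R,8aS)-4,6-bis(TBS-oxy)-4a-methyl-1-methylidene-7-(propan-2-yl)decahydronaphthalen-2-ol | C=C1[C@@H](O)C[C@@H](O[Si](C)(C)C(C)(C)C)[C@]2(C)C[C@H](O[Si](C)(C)C(C)(C)C)[C@@H](C(C)C)C[C@@H]12 | intermediate
16 | caffeic acid, (2E)-3-(3,4-dihydroxyphenyl)prop-2-enoic acid | O=C(O)/C=C/c1ccc(O)c(O)c1 | starting material
17 | tert-butyldimethylsilyl (2E)-3-[3,4-bis(TBS-oxy)phenyl]prop-2-enoate | O=C(O[Si](C)(C)C(C)(C)C)/C=C/c1ccc(O[Si](C)(C)C(C)(C)C)c(O[Si](C)(C)C(C)(C)C)c1 | intermediate (not isolated)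
18 | (2E)-3-[3,4-bis(TBS-oxy)phenyl]prop-2-enoic acid | O=C(O)/C=C/c1ccc(O[Si](C)(C)C(C)(C)C)c(O[Si](C)(C)C(C)(C)C)c1 | intermediate
19 | tetrasilylated ester of 15 with 18 | C=C1[C@@H](OC(=O)/C=C/c2ccc(O[Si](C)(C)C(C)(C)C)c(O[Si](C)(C)C(C)(C)C)c2)C[C@@H](O[Si](C)(C)C(C)(C)C)[C@]2(C)C[C@H](O[Si](C)(C)C(C)(C)C)[C@@H](C(C)C)C[C@@H]12 | intermediate
20 | (2S,4R,4aR,6S,7R,8aS)-4,6-dihydroxy-4a-methyl-1-methylidene-7-(propan-2-yl)decahydronaphthalen-2-yl (2E)-3-(3,4-dihydroxyphenyl)prop-2-enoate | C=C1[C@@H](OC(=O)/C=C/c2ccc(O)c(O)c2)C[C@@H](O)[C@]2(C)C[C@H](O)[C@@H](C(C)C)C[C@@H]12 | target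

**Step count and risks**

Total steps: 12. Longest linear sequence: 11 steps (steps 1–9, 11 and 12); step 10 is a one-step side branch.

Steps most likely to fail:

1. Step 9 (key step). Nickel-mediated oligomerization or hydrosilylation of the terminal alkyne, or direct hydrosilylation of the aldehyde, may outrun ring closure, and closure may proceed with eroded facial control at C3. Fallback (Nozaki–Hiyama–Kishi closure of the same bond): it sets out from 12. Markovnikov hydroiodination of the alkyne (B-iodo-9-BBN, pentane, −20 °C; then AcOH) gives the 2-iodoalkene F1. Lemieux–Johnson cleavage (OsO4 cat., NaIO4, 2,6-lutidine) gives the iodo aldehyde F2. CrCl2 (6 equiv) with NiCl2 (2 mol%) in DMSO at high dilution adds the alkenylchromium to the aldehyde and comes back to the route at 15. Should this closure favour the axial carbinol, the 3-epimer F3, Dess–Martin oxidation to the exocyclic enone F4 and NaBH4/CeCl3·7H2O reduction (axial hydride delivery) also return 15.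

2. Step 2. The trisubstituted, doubly activated dienophile may react sluggishly or with insufficient regio- or enantioselectivity. Fallback (racemic cycloaddition, then enzymatic resolution): it sets out from 3 and 4. Et2AlCl (CH2Cl2, −78 °C) gives 5 together with its enantiomer, ent-adduct F5. Step 3 on the mixture gives 7 together with the ent-lactone F6. Lipase-catalysed acylation (Amano lipase PS, vinyl acetate, t-BuOMe) converts the (R)-carbinol enantiomer into the acetate F7 and leaves 7, where the route is rejoined.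

3. Step 3. The hydroboration may lose facial selectivity on the conformationally mobile cyclohexene, or borane may attack the ester. Fallback (conformational locking before hydroboration): it sets out from 5. NaBH4 (MeOH, 0 °C) reduces only the aldehyde and p-TsOH closes the unsaturated trans-fused lactone F8, in which the C14 methyl is fixed pseudoaxial. BH3·SMe2 (1.1 equiv, THF, 0 °C) then NaBO3·4H2O hydroborates this rigid bicycle from the α face and returns to the route at 7.

Further compounds
F1 | step 9 | bis-TBS ether 12 with 1-iodoethenyl in place of ethynyl on C5 | C=CC[C@@H](O[Si](C)(C)C(C)(C)C)[C@]1(C)C[C@H](O[Si](C)(C)C(C)(C)C)[C@@H](C(C)C)C[C@H]1C(I)=C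
F2 | step 9 | aldehyde 13 with 1-iodoethenyl in place of ethynyl on C5 | O=CC[C@@H](O[Si](C)(C)C(C)(C)C)[C@]1(C)C[C@H](O[Si](C)(C)C(C)(C)C)[C@@H](C(C)C)C[C@H]1C(I)=C
F3 | step 9 | 3-epimer of 15 (axial 3α-hydroxyl) | C=C1[C@H](O)C[C@@H](O[Si](C)(C)C(C)(C)C)[C@]2(C)C[C@H](O[Si](C)(C)C(C)(C)C)[C@@H](C(C)C)C[C@@H]12
F4 | step 9 | (4R,4aR,6S,7R,8aR)-4,6-bis(TBS-oxy)-4a-methyl-1-methylidene-7-(propan-2-yl)octahydronaphthalen-2(1H)-one | C=C1C(=O)C[C@@H](O[Si](C)(C)C(C)(C)C)[C@]2(C)C[C@H](O[Si](C)(C)C(C)(C)C)[C@@H](C(C)C)C[C@@H]12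
F5 | step 2 | ethyl (1S,6S)-6-formyl-6-methyl-3-(propan-2-yl)cyclohex-3-ene-1-carboxylate (enantiomer of 5) | O=C[C@@]1(C)CC=C(C(C)C)C[C@@H]1C(=O)OCC
F6 | step 2 | (3aS,5R,6S,7aS)-5-hydroxy-3a-methyl-6-(propan-2-yl)hexahydro-2-benzofuran-1(3H)-one (enantiomer of 7) | O=C1OC[C@@]2(C)C[C@@H](O)[C@H](C(C)C)C[C@H]12
F7 | step 2 | acetate of F6 | O=C1OC[C@@]2(C)C[C@@H](OC(C)=O)[C@H](C(C)C)C[C@H]12
F8 | step 3 | (3aR,7aR)-3a-methyl-6-(propan-2-yl)-3a,4,7,7a-tetrahydro-2-benzofuran-1(3H)-one | O=C1OC[C@]2(C)CC=C(C(C)C)C[C@@H]12
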